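**Assumption (chemistry):** the transient stereocentres in 17, 22 and 23 and the chlorine-bearing carbon of 16 are carried as mixtures, because all of them become sp2 carbons in 18 and 24. The carbon numbering C1–C14 defined in the analysis is used for every intermediate.

## Analysis of the target

The target is a 14-membered carbocycle, numbered here from the isopropenyl-bearing carbon C1 through C2, the C3=C4 enoate alkene (methyl ester on C4), the secondary carbinol C5, the ketone C6, C7, the tertiary methyl carbinol C8, C9, the furan carbons C10–C13 (methyl ester on C12) and C14 back to C1. The furan oxygen bridges C10 and C13, so the molecule is a 2,5-furanophane. It has three stereocentres, C1 (S), C5 (S) and C8 (R), and one stereogenic alkene (3E). C5 and C8 are 1,4-related across the C6 ketone, whereas C1 is insulated from both by the alkene on one side and the furan on the other, so no centre can direct another through a short tether. The sensitive functions are: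

- the β-hydroxy ketone C6–C8 (retro-aldol, dehydration);
- C5–H, which is α to the ketone, α to oxygen and allylic, and so prone to epimerisation under base;
- the furfuryl methylenes C9 and C14 and the acid-sensitive isopropenyl group;
- two methyl esters that must not be confused with the carboxyl carbon that becomes C6.

The synthesis is hard because the large ring has little conformational bias, C8 is a remote tertiary centre, and reactivity must be generated at C7 without touching the more acidic C5. The plan rests on the fact that C6(=O)–C7H2–C8(OH)(CH3) is an aldol triad. Its acceptor is a methyl ketone (C8, its methyl and C9) on furan C10, an acetonyl group that a levulinate can supply, and its donor can be fixed at C7 by a halogen.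

## Retrosynthetic reasoning

**32 to 31.** The C5 hydroxyl is carried as a tert-butyldimethylsilyl ether and released last with buffered fluoride. The ether keeps a proton source away from the enolate in the ring closure and allows the neighbouring carboxyl to be activated earlier.

**31 to 30 (C7–C8).** This is the only ring bond whose cleavage leaves native functionality on both sides: a ketone at C6 and a methyl ketone at C8, with no redox or protecting-group adjustment after closure. Cutting at C3=C4 would need an olefination reagent on C4 next to the labile C5; cutting at C9–C10 or C13–C14 would need sp2–sp3 couplings on a fully substituted furan. The forward reaction must form the C6 enolate at C7 only, in a molecule whose C5–H and C9–H are more acidic. Reductive generation from a C7–Br bond by divalent samarium achieves this without base, and the same step closes the ring and sets C8.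

**30 to 29 to 26 (C6–C7).** The bromomethyl ketone is traced to a carboxylic acid at C6 by a one-carbon diazo homologation and hydrobromination. The C8 ketone stays masked as a dioxolane until the homologation is done. This puts C6 at the acid level, which is what a malate carboxyl offers.

**26 to 24 to 23 to 20 + 21 (C3=C4).** The alkene is cut in the sense of a Stobbe condensation: the dianion of 21 adds to the C3 aldehyde of 20, the new C3 hydroxyl lactonises onto the C6 ester to give 23, and base-induced β-elimination opens the lactone. Three things are gained at once: C5 comes from the chiral pool without inversion, the trisubstituted alkene is formed, and the two carboxyls of 21 are told apart (C4 stays a methyl ester, C6 emerges as the free acid 24).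

**20 to 19 to 18 to 12 + 16 (furan).** The furan is cut at O–C10 and C11–C12, a Feist–Benary condensation of β-keto ester 12 with α-chloro aldehyde 16. This places the ester on C12 and the masked acetonyl group on C10 unambiguously and joins two simple fragments. C3 is carried through as a silyl-protected primary alcohol, then released (19) and oxidised (20).

**16 to 15 to 14 to 13.** The chloro aldehyde comes from 13 by ketalisation, half-reduction of the ester and α-chlorination; the ketal carbon is C8.

**12 to 9 + 10, and 9 to 6 to 4 to 2 to 1.** C12–C13 is made by acylating malonate half-ester 10 with acid 9. Acid 9 comes from lactone 6, which stores C13 at the acid level and C3 at the alcohol level. The C13–C14–C1–C2–C3 unit comes from 1 by excising the methyl-bearing ring carbon: epoxidation, hydrolysis and glycol/ketol cleavage give 4. The ring methylene next to the ketone of 1 becomes C14 and the allylic methylene becomes C2, so the (S)-configuration of 1 maps directly onto C1. The two arms are distinguished only by oxidation level, which is why they are never equalised.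

## Alternatives that were turned down

**Alternative 1:** Disconnection: the macrocycle is cut at C9–C10, drawn as an alkyne, and the furan is taken apart at O–C10, so the open-chain diyne A1 carries the C8 propargylic carbinol (triethylsilyl ether) and the C12–C13 β-keto ester as its silyl enol ether. Forward: the alkylidyne [Mo(≡CC6H4-4-OMe)(OSiPh3)3] would close A1 to cycloalkyne A2 with loss of 2-butyne; desilylation and 5-exo-dig attack of the C13 enol oxygen on C10 would then form the furan.
- For: alkyne metathesis ignores the isopropenyl and enoate alkenes, large cycloalkynes form dependably, and C8 would be set in an open chain before ring closure. On stereochemical certainty at C8 this plan is stronger than the chosen one.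
- Against: C8 would have to be made enantioselectively at a methyl ketone with no nearby control element; the alkyne beside the fully substituted C8 is hindered; the Lewis-acidic alkylidyne must tolerate the enolisable C6 ketone next to C5; three silyl groups must be differentiated before the furan can form.
- Comparison: the chosen route gives up certainty at C8 for brevity. Its aldol makes the C6–C8 unit and the ring in one step, and the furan is in place early from a robust condensation.

**Alternative 2:** Disconnection: the first ring is closed through oxygen (O–C13), giving the 12-membered propargyl vinyl ether A3; the carbocycle then arises by ring expansion at C11–C12. Forward: (Ph3P)AuCl with AgSbF6 would trigger the propargyl Claisen shift of A3 to a 14-membered allenyl β-keto ester, whose C13 oxygen closes onto C10 to give the furan of A4.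
- For: the hard C–C ring closure is replaced by an easy C–O macrocyclisation, furan and carbocycle appear in one catalytic cascade, and C8 is again fixed beforehand, an advantage over the chosen plan.
- Against: the shift must bring C11 and C12 together across a 12-membered ring through an ordered array for which there is no guide; the C9 carbinol is neopentylic and would etherify reluctantly; a stereocentre at C9 is made only to be destroyed; the cationic gold catalyst can bind the isopropenyl group, the enoate and the C6 ketone.
- Comparison: the cascade is established for open-chain propargyl vinyl ethers, not as a ring expansion, so risk sits in two places instead of one. The chosen route is shorter and concentrates its risk in a single step with closer precedent.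

**Alternative 3:** Disconnection: the β-hydroxy ketone is masked as an isoxazoline and the ring is cut at C6–C7 and O–C8; the open-chain aldoxime A5 carries a 2-methylallyl group on furan C10. Forward: oxidation of the oxime (NaOCl or PhI(OAc)2) gives a nitrile oxide that adds to the 1,1-disubstituted alkene with oxygen at C8, closing the isoxazoline and the carbocycle of A6; N–O cleavage and imine hydrolysis would release the aldol.
- For: intramolecular nitrile oxide cycloadditions close large rings, the regiochemistry is dependable, no enolate is involved, and the isoxazoline protects the aldol from retro-aldol and dehydration. In robustness of the ring-closing event it is at least equal to the chosen plan.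
- Against: the isopropenyl group on C1 is an equally good dipolarophile and competes; the C8 face is as uncontrolled as in the chosen step; unmasking needs an N–O reduction (for example Mo(CO)6) that spares two alkenes and the furan and passes through an α-silyloxy imine whose enamine tautomer endangers C5; two steps are added after ring closure.
- Comparison: the chosen route delivers the aldol directly, and its ring closure is reversible, which offers a way to correct C8 that a cycloaddition cannot.

Key step: step 17

## Route

Step 1
Reactants: 1 (S)-carvone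
Product: 2 (1S,4S,6S)-1-methyl-4-(prop-1-en-2-yl)-7-oxabicyclo[4.1.0]heptan-2-one
Conditions: 30% aq. H2O2, NaOH (0.3 equiv), MeOH, 0 °C
Reagents that add atoms: hydrogen peroxide, OO
Why: Weitz–Scheffer nucleophilic epoxidation attacks only the electron-poor enone alkene and leaves the isopropenyl group alone; hydroperoxide should add anti to the ring substituent, though both new centres are excised in step 2.

Step 2
Reactants: 2 (epoxy ketone)
Product: 4 (3S)-5-oxo-3-(prop-1-en-2-yl)pentanoic acid, via ketodiol 3 (not isolated)
Conditions: 1.5 M aq. H2SO4, THF, rt; then NaIO4 (2.5 equiv), THF/H2O, 0 °C → rt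
Reagents that add atoms: water, O
Why: Acid-catalysed epoxide hydrolysis gives the α,β-dihydroxy ketone, and Malaprade cleavage of its ketol and diol bonds turns the ketone carbon into CO2H and the secondary carbinol into CHO while the methyl-bearing carbon leaves as acetic acid. The stereocentre is β to both new carbonyls and cannot epimerise, and the two arms stay different (acid and aldehyde).

Step 3
Reactants: 4 (aldehyde acid)
Product: 6 (4S)-4-(prop-1-en-2-yl)oxan-2-one, via hydroxy acid 5 (not isolated)
Conditions: NaOH (1 equiv), NaBH4, EtOH/H2O, 0 °C; then 2 M HCl to pH 2, rt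
Reagents that add atoms: none
Why: Borohydride reduces the aldehyde but not the carboxylate, and the δ-hydroxy acid should lactonise on acidification; the stereocentre is untouched and the lactone keeps C13 at the acid level and C3 at the alcohol level.

Step 4
Reactants: 6 (lactone)
Product: 9 (3S)-5-[(tert-butyldimethylsilyl)oxy]-3-(prop-1-en-2-yl)pentanoic acid, via potassium hydroxy carboxylate 7 (not isolated), via bis-silyl derivative 8 (not isolated)
Conditions: KOH (1.05 equiv), MeOH/H2O, rt, evaporation; TBSCl (2.4 equiv), imidazole, DMF, rt; then K2CO3, MeOH/THF/H2O, rt; pH 5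
Reagents that add atoms: potassium hydroxide, [K+].[OH-]; tert-butyldimethylsilyl chloride, CC(C)(C)[Si](C)(C)Cl
Why: Saponification, exhaustive silylation and selective hydrolysis of the labile silyl ester is the standard conversion of a lactone into an ω-silyloxy acid.

Step 5
Reactants: 9 (silyloxy acid); 10 potassium methyl malonate
Product: 12 methyl (5S)-7-[(tert-butyldimethylsilyl)oxy]-3-oxo-5-(prop-1-en-2-yl)heptanoate, via acyl imidazolide 11 (not isolated)
Conditions: 1,1'-carbonyldiimidazole, THF, rt; then 10 (1.5 equiv), MgCl2, Et3N, MeCN, rt → 40 °C; cold 0.5 M HCl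
Reagents that add atoms: none
Why: Masamune–Brooks chain extension: the magnesium enolate of the malonate half-ester is C-acylated by the acyl imidazolide and decarboxylates on work-up, forming C12–C13 under near-neutral conditions that the silyl ether and the alkene tolerate.

Step 6
Reactants: 13 ethyl levulinate
Product: 14 ethyl 3-(2-methyl-1,3-dioxolan-2-yl)propanoate
Conditions: ethylene glycol, p-toluenesulfonic acid monohydrate (cat.), PhMe, reflux, Dean–Stark
Reagents that add atoms: ethylene glycol, OCCO
Why: Standard ketalisation; the ketone reacts and the ester does not, and water is removed azeotropically.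

Step 7
Reactants: 14 (ketal ester)
Product: 15 3-(2-methyl-1,3-dioxolan-2-yl)propanal
Conditions: i-Bu2AlH (1.05 equiv), CH2Cl2, −78 °C; MeOH, then aq. KNaC4H4O6
Reagents that add atoms: none
Why: Partial reduction of the ester stops at the tetrahedral aluminium hemiacetal at −78 °C and releases the aldehyde on work-up.

Step 8
Reactants: 15 (ketal aldehyde)
Product: 16 rac-2-chloro-3-(2-methyl-1,3-dioxolan-2-yl)propanal
Conditions: N-chlorosuccinimide, DL-proline (10 mol %), CH2Cl2, 0 °C → rt; used crude
Reagents that add atoms: N-chlorosuccinimide, O=C1CCC(=O)N1Cl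
Why: Enamine-catalysed α-chlorination of an aldehyde; the racemate is sufficient because this carbon becomes furan C10.

Step 9
Reactants: 12 (β-keto ester); 16 (α-chloro aldehyde)
Product: 18 methyl 2-{(2S)-4-[(tert-butyldimethylsilyl)oxy]-2-(prop-1-en-2-yl)butyl}-5-[(2-methyl-1,3-dioxolan-2-yl)methyl]furan-3-carboxylate, via hydroxydihydrofuran 17 (not isolated)
Conditions: Et3N (1.5 equiv), CH2Cl2, 0 °C → rt; aqueous wash; then pyridinium p-toluenesulfonate (cat.), 4 Å molecular sieves, PhMe, 45 °C
Reagents that add atoms: none
Why: Feist–Benary furan synthesis: the active methylene C12 adds to the aldehyde (which becomes C11), the enol oxygen displaces chloride in a 5-exo-tet closure (making O–C10), and mild anhydrous acid dehydrates to the aromatic ring without opening the dioxolane.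

Step 10
Reactants: 18 (furan silyl ether)
Product: 19 methyl 2-[(2S)-4-hydroxy-2-(prop-1-en-2-yl)butyl]-5-[(2-methyl-1,3-dioxolan-2-yl)methyl]furan-3-carboxylate
Conditions: Bu4NF (1.2 equiv), THF, 0 °C → rt
Reagents that add atoms: none
Why: Fluoride cleaves the primary silyl ether; the ketal and both esters are unaffected.

Step 11
Reactants: 19 (furan alcohol)
Product: 20 methyl 5-[(2-methyl-1,3-dioxolan-2-yl)methyl]-2-[(2R)-4-oxo-2-(prop-1-en-2-yl)butyl]furan-3-carboxylate
Conditions: Dess–Martin periodinane, NaHCO3, CH2Cl2, 0 °C → rt
Reagents that add atoms: none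
Why: Buffered periodinane oxidation stops at the aldehyde; the stereocentre is β to the carbonyl and is not touched (the descriptor changes to R only because the CHO arm now outranks the furylmethyl arm).

Step 12
Reactants: 20 (furan aldehyde); 21 dimethyl (S)-malate
Product: 23 methyl (4S)-4-hydroxy-2-{(2S)-3-[3-(methoxycarbonyl)-5-[(2-methyl-1,3-dioxolan-2-yl)methyl]furan-2-yl]-2-(prop-1-en-2-yl)propyl}-5-oxooxolane-3-carboxylate, via aldol diol 22 (not isolated)
Conditions: 21 (1.4 equiv), LiN(SiMe3)2 (2.9 equiv), THF, −78 → −20 °C; 20, −78 °C; AcOH; then 10-camphorsulfonic acid (10 mol %), CH2Cl2, rt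
Reagents that add atoms: none
Why: Aldol addition of the alkoxide–enolate dianion of malate, which cannot β-eliminate because the alkoxide is not a leaving group, followed by 5-exo-trig lactonisation of the new C3 hydroxyl onto the C6 ester, which sets the two malate carboxyls apart. C5 keeps the configuration of 21; the new centres at C3 and C4 form as a mixture and are both removed in step 13.

Step 13
Reactants: 23 (hydroxy lactone)
Product: 24 (2S,3E,6S)-2-hydroxy-3-(methoxycarbonyl)-7-{3-(methoxycarbonyl)-5-[(2-methyl-1,3-dioxolan-2-yl)methyl]furan-2-yl}-6-(prop-1-en-2-yl)hept-3-enoic acid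
Conditions: LiN(SiMe3)2 (2.3 equiv), THF, −78 → 0 °C; then cold 1 M HCl to pH 3
Reagents that add atoms: none
Why: This is the second stage of a Stobbe condensation: after O–H deprotonation the C4 ester enolate expels the ring carboxylate (E1cB), forming C3=C4 and freeing the C6 acid, while the C5 alkoxide can neither leave nor allow deprotonation at C5. The E-alkene is expected because the C3 hydrogen, not the chain, turns toward the planar ester enolate as the ring opens, the usual outcome of Stobbe condensations of aldehydes.

Step 14
Reactants: 24 (hydroxy acid)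
Product: 26 (2S,3E,6S)-2-[(tert-butyldimethylsilyl)oxy]-3-(methoxycarbonyl)-7-{3-(methoxycarbonyl)-5-[(2-methyl-1,3-dioxolan-2-yl)methyl]furan-2-yl}-6-(prop-1-en-2-yl)hept-3-enoic acid, via silyl ester 25 (not isolated)
Conditions: TBSCl (2.6 equiv), imidazole, DMF, rt; then K2CO3, MeOH/THF/H2O, 0 °C; pH 4–5
Reagents that add atoms: tert-butyldimethylsilyl chloride, CC(C)(C)[Si](C)(C)Cl
Why: Silylation of both hydroxyl and carboxyl followed by mild hydrolysis of the silyl ester is the standard protection of an α-hydroxy acid; once the carboxylate forms, C5–H is no longer acidic.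

Step 15
Reactants: 26 (silyloxy acid)
Product: 29 methyl 2-[(2S,4E,6S)-8-bromo-6-[(tert-butyldimethylsilyl)oxy]-5-(methoxycarbonyl)-7-oxo-2-(prop-1-en-2-yl)oct-4-en-1-yl]-5-[(2-methyl-1,3-dioxolan-2-yl)methyl]furan-3-carboxylate, via acid chloride 27 (not isolated), via diazoketone 28 (not isolated)
Conditions: 1-chloro-N,N,2-trimethylprop-1-en-1-amine (1.2 equiv), CH2Cl2, 0 °C; CH2N2 (3 equiv), Et2O, 0 °C, 1 h; N2 purge; then 48% aq. HBr (1.2 equiv), 0 °C, 10 min; NaHCO3
Reagents that add atoms: diazomethane, C=[N+]=[N-]; hydrogen bromide, Br
Why: The acid chloride is formed under neutral conditions, acylates diazomethane (the first stage of an Arndt–Eistert sequence) and the diazoketone is protonated and displaced by bromide with loss of N2, which introduces C7 and the bromine without an enolate at C5. The trisubstituted enoate is a poor dipolarophile, so cold, short exposure to diazomethane should avoid pyrazoline formation.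

Step 16
Reactants: 29 (bromoketone ketal)
Product: 30 methyl 2-[(2S,4E,6S)-8-bromo-6-[(tert-butyldimethylsilyl)oxy]-5-(methoxycarbonyl)-7-oxo-2-(prop-1-en-2-yl)oct-4-en-1-yl]-5-(2-oxopropyl)furan-3-carboxylate
Conditions: p-toluenesulfonic acid monohydrate (10 mol %), acetone/H2O (10:1), rt
Reagents that add atoms: water, O
Why: Acid-catalysed ketal hydrolysis with a non-nucleophilic acid releases the C8 methyl ketone; the bromomethyl ketone is stable to acid and the electron-poor α-keto silyl ether is slow to cleave.

Step 17
Reactants: 30 (seco bromoketone)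
Product: 31 C5 tert-butyldimethylsilyl ether of the target: (1S,3E,5S,8R)-configured 14-membered furanophane with free C8 hydroxyl
Conditions: SmI2 (2.2 equiv, 0.1 M in THF), THF, −78 °C, slow addition of 30 (final 0.003 M); pH 7 buffer
Reagents that add atoms: none
Why: Two electron transfers from divalent samarium cleave the C7–Br bond and leave an oxygen-bound trivalent samarium enolate whose double bond is fixed between C6 and C7, so C7 becomes the nucleophile although C5–H and C9–H are more acidic and no base is present. The closest known reaction type is the SmI2-mediated intramolecular Reformatsky-type aldol of α-halo carbonyl compounds, which closes medium and large rings onto aldehydes and smaller rings onto ketones; a ketone acceptor in a large ring is the extension asked of it here. The ring closes in a 14-exo-trig mode (enolate double bond endocyclic, the attacked C8=O exocyclic), helped by the rigid E-enoate and furan units between the reacting ends. C8 is set in a closed six-membered transition state in which the enolate oxygen and the C8 carbonyl share samarium; which ketone face is presented depends on the conformation of the forming ring and on the bulky C5 silyloxy group next to the enolate, and cannot be predicted with confidence. The diastereomers may therefore need separation, and warming the samarium aldolate to allow retro-aldol and re-closure is a possible correction. The step needs reduction of C–Br in preference to the α-silyloxy ketone, the enoate and the esters (C–Br is by far the most reducible site and only 2.2 equiv are used at −78 °C), addition to the ketone in preference to proton transfer from C9–H or five-membered Claisen attack on the C4 ester (samarium enolates are weakly basic and add to esters sluggishly), and cyclisation over oligomerisation (slow addition at high dilution). The C5 silyloxy group is α' to the enolate, not β to its carbon, so it cannot be expelled.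

Step 18
Reactants: 31 (macrocyclic silyl ether)
Product: 32 target CNP0225662.1: (1S,3E,5S,8R)-5,8-dihydroxy-8-methyl-6-oxo-1-(prop-1-en-2-yl) 14-membered 2,5-furanophane with methyl esters on C4 and C12
Conditions: HF·pyridine, pyridine, THF, 0 °C → rt
Reagents that add atoms: none
Why: Buffered fluoride removes the secondary silyl ether without base, so the α-hydroxy ketone and the β-hydroxy ketone are not exposed to enolising or retro-aldol conditions.

## Compound list

1 | (S)-carvone | C=C(C)[C@H]1CC=C(C)C(=O)C1 | starting material
2 | (1S,4S,6S)-1-methyl-4-(prop-1-en-2-yl)-7-oxabicyclo[4.1.0]heptan-2-one | C=C(C)[C@H]1C[C@@H]2O[C@]2(C)C(=O)C1 | intermediate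
3 | (2S,3R,5S)-2,3-dihydroxy-2-methyl-5-(prop-1-en-2-yl)cyclohexan-1-one | C=C(C)[C@H]1C[C@@H](O)[C@](C)(O)C(=O)C1 | intermediate
4 | (3S)-5-oxo-3-(prop-1-en-2-yl)pentanoic acid | C=C(C)[C@H](CC(=O)O)CC=O | intermediate
5 | (3S)-5-hydroxy-3-(prop-1-en-2-yl)pentanoic acid | C=C(C)[C@H](CC(=O)O)CCO | intermediate
6 | (4S)-4-(prop-1-en-2-yl)oxan-2-one | C=C(C)[C@H]1CCOC(=O)C1 | intermediate
7 | potassium (3S)-5-hydroxy-3-(prop-1-en-2-yl)pentanoate | C=C(C)[C@H](CC(=O)[O-])CCO.[K+] | intermediate
8 | tert-butyldimethylsilyl (3S)-5-[(tert-butyldimethylsilyl)oxy]-3-(prop-1-en-2-yl)pentanoate | C=C(C)[C@H](CC(=O)O[Si](C)(C)C(C)(C)C)CCO[Si](C)(C)C(C)(C)C | intermediate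
9 | (3S)-5-[(tert-butyldimethylsilyl)oxy]-3-(prop-1-en-2-yl)pentanoic acid | C=C(C)[C@H](CC(=O)O)CCO[Si](C)(C)C(C)(C)C | intermediate
10 | potassium methyl malonate (potassium 3-methoxy-3-oxopropanoate) | COC(=O)CC(=O)[O-].[K+] | starting material
11 | 1-{(3S)-5-[(tert-butyldimethylsilyl)oxy]-3-(prop-1-en-2-yl)pentanoyl}-1H-imidazole | C=C(C)[C@H](CC(=O)n1ccnc1)CCO[Si](C)(C)C(C)(C)C | intermediate
12 | methyl (5S)-7-[(tert-butyldimethylsilyl)oxy]-3-oxo-5-(prop-1-en-2-yl)heptanoate | C=C(C)[C@H](CC(=O)CC(=O)OC)CCO[Si](C)(C)C(C)(C)C | intermediate
13 | ethyl levulinate (ethyl 4-oxopentanoate) | CCOC(=O)CCC(C)=O | starting material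
14 | ethyl 3-(2-methyl-1,3-dioxolan-2-yl)propanoate | CCOC(=O)CCC1(C)OCCO1 | intermediate
15 | 3-(2-methyl-1,3-dioxolan-2-yl)propanal | O=CCCC1(C)OCCO1 | intermediate
16 | rac-2-chloro-3-(2-methyl-1,3-dioxolan-2-yl)propanal | O=CC(Cl)CC1(C)OCCO1 | intermediate
17 | methyl 2-{(2S)-4-[(tert-butyldimethylsilyl)oxy]-2-(prop-1-en-2-yl)butyl}-4-hydroxy-5-[(2-methyl-1,3-dioxolan-2-yl)methyl]-4,5-dihydrofuran-3-carboxylate (ring diastereomers) | C=C(C)[C@H](CC1=C(C(=O)OC)C(O)C(CC2(C)OCCO2)O1)CCO[Si](C)(C)C(C)(C)C | intermediate
18 | methyl 2-{(2S)-4-[(tert-butyldimethylsilyl)oxy]-2-(prop-1-en-2-yl)butyl}-5-[(2-methyl-1,3-dioxolan-2-yl)methyl]furan-3-carboxylate | C=C(C)[C@H](Cc1oc(CC2(C)OCCO2)cc1C(=O)OC)CCO[Si](C)(C)C(C)(C)C | intermediate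
19 | methyl 2-[(2S)-4-hydroxy-2-(prop-1-en-2-yl)butyl]-5-[(2-methyl-1,3-dioxolan-2-yl)methyl]furan-3-carboxylate | C=C(C)[C@H](Cc1oc(CC2(C)OCCO2)cc1C(=O)OC)CCO | intermediate
20 | methyl 5-[(2-methyl-1,3-dioxolan-2-yl)methyl]-2-[(2R)-4-oxo-2-(prop-1-en-2-yl)butyl]furan-3-carboxylate | C=C(C)[C@H](Cc1oc(CC2(C)OCCO2)cc1C(=O)OC)CC=O | intermediate
21 | dimethyl (S)-malate | COC(=O)C[C@H](O)C(=O)OC | starting material
22 | dimethyl (2S)-2-hydroxy-3-{(3S)-1-hydroxy-4-[3-(methoxycarbonyl)-5-[(2-methyl-1,3-dioxolan-2-yl)methyl]furan-2-yl]-3-(prop-1-en-2-yl)butyl}butanedioate (mixture at the two new centres) | C=C(C)[C@H](Cc1oc(CC2(C)OCCO2)cc1C(=O)OC)CC(O)C(C(=O)OC)[C@H](O)C(=O)OC | intermediate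
23 | methyl (4S)-4-hydroxy-2-{(2S)-3-[3-(methoxycarbonyl)-5-[(2-methyl-1,3-dioxolan-2-yl)methyl]furan-2-yl]-2-(prop-1-en-2-yl)propyl}-5-oxooxolane-3-carboxylate (mixture at lactone C2 and C3) | C=C(C)[C@H](Cc1oc(CC2(C)OCCO2)cc1C(=O)OC)CC1OC(=O)[C@@H](O)C1C(=O)OC | intermediate
24 | (2S,3E,6S)-2-hydroxy-3-(methoxycarbonyl)-7-{3-(methoxycarbonyl)-5-[(2-methyl-1,3-dioxolan-2-yl)methyl]furan-2-yl}-6-(prop-1-en-2-yl)hept-3-enoic acid | C=C(C)[C@H](Cc1oc(CC2(C)OCCO2)cc1C(=O)OC)C/C=C(/C(=O)OC)[C@H](O)C(=O)O | intermediate
25 | tert-butyldimethylsilyl ester of 26 | C=C(C)[C@H](Cc1oc(CC2(C)OCCO2)cc1C(=O)OC)C/C=C(/C(=O)OC)[C@H](O[Si](C)(C)C(C)(C)C)C(=O)O[Si](C)(C)C(C)(C)C | intermediate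
26 | (2S,3E,6S)-2-[(tert-butyldimethylsilyl)oxy]-3-(methoxycarbonyl)-7-{3-(methoxycarbonyl)-5-[(2-methyl-1,3-dioxolan-2-yl)methyl]furan-2-yl}-6-(prop-1-en-2-yl)hept-3-enoic acid | C=C(C)[C@H](Cc1oc(CC2(C)OCCO2)cc1C(=O)OC)C/C=C(/C(=O)OC)[C@H](O[Si](C)(C)C(C)(C)C)C(=O)O | intermediate
27 | acid chloride of 26 | C=C(C)[C@H](Cc1oc(CC2(C)OCCO2)cc1C(=O)OC)C/C=C(/C(=O)OC)[C@H](O[Si](C)(C)C(C)(C)C)C(=O)Cl | intermediate
28 | methyl 2-[(2S,4E,6S)-6-[(tert-butyldimethylsilyl)oxy]-8-diazo-5-(methoxycarbonyl)-7-oxo-2-(prop-1-en-2-yl)oct-4-en-1-yl]-5-[(2-methyl-1,3-dioxolan-2-yl)methyl]furan-3-carboxylate | C=C(C)[C@H](Cc1oc(CC2(C)OCCO2)cc1C(=O)OC)C/C=C(/C(=O)OC)[C@H](O[Si](C)(C)C(C)(C)C)C(=O)C=[N+]=[N-] | intermediate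
29 | methyl 2-[(2S,4E,6S)-8-bromo-6-[(tert-butyldimethylsilyl)oxy]-5-(methoxycarbonyl)-7-oxo-2-(prop-1-en-2-yl)oct-4-en-1-yl]-5-[(2-methyl-1,3-dioxolan-2-yl)methyl]furan-3-carboxylate | C=C(C)[C@H](Cc1oc(CC2(C)OCCO2)cc1C(=O)OC)C/C=C(/C(=O)OC)[C@H](O[Si](C)(C)C(C)(C)C)C(=O)CBr | intermediate
30 | methyl 2-[(2S,4E,6S)-8-bromo-6-[(tert-butyldimethylsilyl)oxy]-5-(methoxycarbonyl)-7-oxo-2-(prop-1-en-2-yl)oct-4-en-1-yl]-5-(2-oxopropyl)furan-3-carboxylate | C=C(C)[C@H](Cc1oc(CC(C)=O)cc1C(=O)OC)C/C=C(/C(=O)OC)[C@H](O[Si](C)(C)C(C)(C)C)C(=O)CBr | intermediate
31 | C5 tert-butyldimethylsilyl ether of the target, (1S,3E,5S,8R) | C=C(C)[C@H]1C/C=C(/C(=O)OC)[C@H](O[Si](C)(C)C(C)(C)C)C(=O)C[C@](C)(O)CC2=CC(C(=O)OC)=C(C1)O2 | intermediate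
32 | CNP0225662.1, (1S,3E,5S,8R) in the C1–C14 numbering | C=C(C)[C@H]1C/C=C(/C(=O)OC)[C@H](O)C(=O)C[C@](C)(O)CC2=CC(C(=O)OC)=C(C1)O2 | target

## Step count and least certain steps

Total: 18 steps. Longest linear sequence: 15 steps (steps 1–5 and 9–18); steps 6–8 prepare fragment 16.

**Step 17 (key step).** Two things are most likely to go wrong. The samarium enolate may be quenched by proton transfer from the furfuryl ketone, or react intermolecularly, because a ketone is a slower acceptor than an aldehyde in a ring of this size. The ketone face may also be poorly discriminated, giving both C8 epimers. Fallback: from 30, zinc and Me3SiCl in MeCN should convert the bromoketone regiospecifically into the trimethylsilyl enol ether F1. A Mukaiyama aldol under high dilution (TiCl4, CH2Cl2, −78 °C) would then close the same C7–C8 bond through an open, Lewis-acid-activated transition state with a different facial bias, and return to 31 after aqueous work-up.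

**Step 13.** The ring C3–O bond overlaps poorly with the enolate, so the lithium dianion may open slowly. That would leave time for retro-aldol cleavage at C4–C5 or erode the E/Z ratio. Fallback, setting out from 23 and returning at 29 (bypassing steps 14 and 15):
- silylation (TBSCl, imidazole) gives the silyl ether lactone F2;
- Me(MeO)NH·HCl with Me3Al opens the lactone, which is more reactive than the methyl esters, to the hydroxy N-methoxy-N-methylamide F3;
- mesylation gives the mesylate F4;
- DBU effects an open-chain E1cB elimination, in which C4–H is the only acidic position and the mesylate the only good leaving group, to the E-enoate amide F5;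
- LiCH2Br, generated in situ from CH2Br2 and MeLi·LiBr at −78 °C, adds to the amide to give 29.

**Step 16.** While the dioxolane hydrolyses, the C5 silyl ether may be lost or the ketone may enolise toward C5 under acid, and the bromomethyl ketone limits how long the reaction can run. Fallback: from 26, the same hydrolysis carried out one stage earlier gives the keto acid F6, whose C5–H sits next to a carboxyl rather than a ketone. The one-pot homologation of step 15 then passes through the acid chloride F7 and the diazoketone F8 and returns directly to 30.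

**Step 2.** The isopropenyl group may hydrate during the aqueous acid hydrolysis, and the small, water-soluble aldehyde acid, which equilibrates with a cyclic lactol, may be lost on extraction. Fallback: from 2, the hydrolysis is stopped early and crude 3 is cleaved with Pb(OAc)4 in MeOH/PhH at 0 °C to the neutral, extractable methyl ester aldehyde F9. NaBH4 in MeOH gives the hydroxy ester F10, and catalytic p-toluenesulfonic acid in warm PhMe lactonises it to 6.

## Further compounds

F1 | step 17 | trimethylsilyl enol ether (C6=C7) of the debrominated seco ketone | C=C(C)[C@H](Cc1oc(CC(C)=O)cc1C(=O)OC)C/C=C(/C(=O)OC)[C@H](O[Si](C)(C)C(C)(C)C)C(=C)O[Si](C)(C)C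
F2 | step 13 | tert-butyldimethylsilyl ether of lactone 23 | C=C(C)[C@H](Cc1oc(CC2(C)OCCO2)cc1C(=O)OC)CC1OC(=O)[C@@H](O[Si](C)(C)C(C)(C)C)C1C(=O)OC
F3 | step 13 | ring-opened C3-hydroxy N-methoxy-N-methylamide (C6) with C5 silyl ether | C=C(C)[C@H](Cc1oc(CC2(C)OCCO2)cc1C(=O)OC)CC(O)C(C(=O)OC)[C@H](O[Si](C)(C)C(C)(C)C)C(=O)N(C)OC
F4 | step 13 | C3 methanesulfonate of F3 | C=C(C)[C@H](Cc1oc(CC2(C)OCCO2)cc1C(=O)OC)CC(OS(C)(=O)=O)C(C(=O)OC)[C@H](O[Si](C)(C)C(C)(C)C)C(=O)N(C)OC
F5 | step 13 | (3E)-enoate N-methoxy-N-methylamide with C5 silyl ether | C=C(C)[C@H](Cc1oc(CC2(C)OCCO2)cc1C(=O)OC)C/C=C(/C(=O)OC)[C@H](O[Si](C)(C)C(C)(C)C)C(=O)N(C)OC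
F6 | step 16 | keto acid (26 without the dioxolane) | C=C(C)[C@H](Cc1oc(CC(C)=O)cc1C(=O)OC)C/C=C(/C(=O)OC)[C@H](O[Si](C)(C)C(C)(C)C)C(=O)O
F7 | step 16 | acid chloride of F6 | C=C(C)[C@H](Cc1oc(CC(C)=O)cc1C(=O)OC)C/C=C(/C(=O)OC)[C@H](O[Si](C)(C)C(C)(C)C)C(=O)Cl
F8 | step 16 | diazoketone from F7 | C=C(C)[C@H](Cc1oc(CC(C)=O)cc1C(=O)OC)C/C=C(/C(=O)OC)[C@H](O[Si](C)(C)C(C)(C)C)C(=O)C=[N+]=[N-]
F9 | step 2 | methyl (3S)-5-oxo-3-(prop-1-en-2-yl)pentanoate | C=C(C)[C@H](CC(=O)OC)CC=O
F10 | step 2 | methyl (3S)-5-hydroxy-3-(prop-1-en-2-yl)pentanoate | C=C(C)[C@H](CC(=O)OC)CCO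
A1 | alternative 1 | open-chain bis(methyl-capped) diyne with C12=C13 silyl enol ether | C=C(C)[C@H](C/C(O[Si](C)(C)C(C)(C)C)=C(\CC#CC)C(=O)OC)C/C=C(/C(=O)OC)[C@H](O[Si](C)(C)C(C)(C)C)C(=O)C[C@](C)(O[Si](CC)(CC)CC)C#CC
A2 | alternative 1 | 14-membered cycloalkyne (C9≡C10) | C=C(C)[C@H]1C/C=C(/C(=O)OC)[C@H](O[Si](C)(C)C(C)(C)C)C(=O)C[C@](C)(O[Si](CC)(CC)CC)C#CC/C(C(=O)OC)=C(\C1)O[Si](C)(C)C(C)(C)C
A3 | alternative 2 | 12-membered propargyl vinyl ether closed through O–C13 | C=C(C)[C@H]1C/C=C(/C(=O)OC)[C@H](O[Si](C)(C)C(C)(C)C)C(=O)C[C@](C)(O[Si](CC)(CC)CC)C(C#C)O/C(=C/C(=O)OC)C1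
A4 | alternative 2 | bis-silyl ether of the target (C5 tert-butyldimethylsilyl, C8 triethylsilyl) | C=C(C)[C@H]1C/C=C(/C(=O)OC)[C@H](O[Si](C)(C)C(C)(C)C)C(=O)C[C@](C)(O[Si](CC)(CC)CC)CC2=CC(C(=O)OC)=C(C1)O2
A5 | alternative 3 | C6 aldoxime with a 2-methylallyl group on furan C10 | C=C(C)[C@H](Cc1oc(CC(C)=C)cc1C(=O)OC)C/C=C(/C(=O)OC)[C@H](O[Si](C)(C)C(C)(C)C)C=NO
A6 | alternative 3 | isoxazoline-bridged furanophane | C=C(C)[C@H]1C/C=C(/C(=O)OC)[C@H](O[Si](C)(C)C(C)(C)C)C3=NO[C@@](C)(C3)CC2=CC(C(=O)OC)=C(C1)O2
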